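Whatever the flask does, the Z units charged stay counted: Z, E, Q and D add up to the charge, with one E as two units and one Q as 3. So E is what remains after free Z, Q and D are subtracted, and I build that subtraction for cedar one step at a time.

| flask | Z | temperature | remark | time |
|---|---|---|---|---|
| gamma | 0.28 M | 80 °C | run made earlier |  |
| cedar | 0.14 M | 80 °C |  | 6.0 h |
| oak | 0.14 M | 100 °C |  | 6.0 h |
| birch | 0.14 M | 120 °C |  | 6.0 h |

gamma run (percent of the Z charged)

| time / min | E / % | Z / % |
|---|---|---|
| 2.00 | 29.8 | 71.7 |
| 6.00 | 54.2 | 46.4 |
| 10.0 | 68.1 | 33.0 |
| 15.0 | 74.0 | 25.0 |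
| 20.0 | 78.7 | 19.9 |
| 30.0 | 83.1 | 13.8 |
| 40.0 | 84.5 | 11.8 |

(scatter of a reading: 1 percentage point)

- percent here means Z units held: one E counts as two
- percent here means Z units held: one Q counts as three
- what was read earlier has a scatter of 1 percentage point, one standard deviation
- steps thought possible: 2 Z <-> E; Z -> D; Z + E -> Q
- the earlier runs do not show what temperature does; that part of a forecast is a guess

- which flask leads in amount of E, in percent of the Z charged ("all alike" within 1.5 percentage points) (cedar / oak / birch / all alike)
- how much E is there at the end, in percent of the Z charged: cedar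
- how much E is there at the end, in percent of the Z charged: oak
- how much E is there at the end, in percent of the Z charged: birch

With the main step alone, Z plus E is the charge. In the gamma run the reciprocal of the Z fraction climbs 0.202 min⁻¹. At 0.14 M instead of 0.28 M that climb shrinks in proportion, so the first half-life of Z in cedar is 9.92 min, far shorter than 6.0 h. Z stops where the back step balances. In the gamma run Z is still falling at its last reading of 11.8 %, while cedar is more dilute; these pull opposite ways, so I take that reading as cedar's free Z. E, the resting state of the Z units, then stands at 88.2 %.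

Now I add the leak. At the last gamma reading the balance is short by 3.70 %, with a scatter of 1.4 percentage points. At 6.00 min Z plus E reads 101 %, and a balance with that scatter does not tell Q from D, so booking the shortfall to Q and none to D is my assumption. Q, in fractions of the charge, grows at 3/2 times a constant, the charge, and the fractions of Z and E. Taking the 20.0 min reading as the run's typical product, the shortfall gives the leak constant 0.0141 M⁻¹ min⁻¹. For cedar that means Q of 11.1 %. Since free Z stays put, I take the whole of it from E, which leaves 77.1 %. Temperature is a guess, and I guess cedar leads.

The forecast says cedar leads, with 81 %, 66 % and 42 %, its cedar figure above mine, and reasons that “E should fall with temperature, so cedar likely leads”.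

Cedar leads with 86.1 % of E, against 67.6 % in oak and 31.5 % in birch. At 6.00 h cedar holds Z 9.35 % and Q 4.50 %.

    2 Z ⇌ E (K = 130 M⁻¹, k = 1.30 M⁻¹ min⁻¹, Ea = 69.0 kJ mol⁻¹, ΔH = −53.0 kJ mol⁻¹)
    Z → D (k = 7.00 × 10⁻⁵ min⁻¹, Ea = 119 kJ mol⁻¹)
    Z + E → Q (k = 0.0220 M⁻¹ min⁻¹, Ea = 74.0 kJ mol⁻¹)
    (constants at 100 °C)

With those simulated Z and E, the leak constant gives Q of 8.56 %, about twice what stands there. From 6.00 h to 60.0 h, using the mean product of the two ends, it gives a gain of 62.4 %, against a simulated 25 points. Cedar then holds E 62.6 % at 60.0 h.

The numbers in the tables were computed with constants of no real substance; noise was put on by code.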